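## Structural features

The target is an achiral heptaphenol made of four benzene rings. Rings A and C are phloroglucinol units, each with one methyl ether, joined by a single CH2 between a6 and c1. Ring A (a1 OMe, a3 and a5 OH) carries ketone K1 at a4, leading to ring B (2,4-dihydroxy-6-methylphenyl). Ring C (c2 OMe, c4 and c6 OH) carries ketone K2 at c5, leading to ring D (4-hydroxy-2-methoxy-6-methylphenyl). There is no stereocentre, so no stereocentres stand next to each other; the only stereogenic atom that appears on the way is a racemic carbinol carbon that ends as K1. Both ketones are tetra-ortho-substituted benzophenones placed between two oxygen-bearing carbons, and the two halves differ only by one O-methyl group (ring D against ring B). The difficulty is therefore to form two very hindered aryl–CO bonds at defined positions of rings whose open positions an electrophile cannot tell apart. Fragile elements are the free polyphenol (air oxidation), the electron-rich diarylmethane (acid-induced cleavage or further alkylation), the 2,2'-dihydroxybenzophenone units (xanthone formation on heating) and the two aryl methyl ethers, which rule out methyl as a protecting group and Lewis-acid dealkylation at the end. The key step uses the contiguous array c4(O)–c5(C=O)–c6(OH)–c1(CH2) of ring C: an acyl carbon and a hydroxyl on neighbouring carbons, with a further oxygen on the far side of the acyl carbon, is the pattern left when a carboxylate oxygen adds to the remote end of a 3-alkoxyaryne and the acyl group then moves from oxygen to carbon.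

## Logic of the disconnections

23 ⇒ 22. The six O–CH2Ph bonds are cut. Benzyl is the only mask on the phenols that must be free at the end, so one neutral hydrogenolysis finishes the synthesis and the two methyl ethers are never at risk. The demand is that both hindered ketones and the bridge CH2 survive hydrogen over palladium.

22 ⇒ 18 + 20 (through 21). The c5–CO bond of K2 and the c6–O bond are cut together. This removes ring D as a simple benzoic acid and reduces ring C to an aryne, so the tetra-ortho ketone is made intramolecularly and the c6 hydroxyl is released in the same operation. The forward step needs oxygen attack at c6 and not c5, and acyl transfer to the c5 anion faster than its protonation.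

18 ⇒ 17 ⇒ 16. The S–O bond of the triflate and the K1 carbonyl (taken back to a carbinol) are cut. K1 is kept at the alcohol level until all organolithium chemistry is over, so no diaryl ketone ever meets butyllithium. The demand is sulfonylation of the phenol without touching the hindered doubly benzylic alcohol, then oxidation of a very congested carbinol beside an aryl silane.

16 ⇒ 11 + 14 (through 15). The a4–CH(OH) bond and the c5–Si bond are cut. Both carbons lie between two oxygens, where bromine can be placed without ambiguity, and one butyllithium operation converts both bromides. The forward step requires the two aryllithiums to take different courses; this is secured because only the ring C one has an O–Si group beside it.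

11 ⇒ 10 ⇒ 9. The O–Si bond and the c4 O–CH2Ph bond are cut, leaving a ring C diol. The gain is that the two ring C oxygens are told apart only after the bridge exists, when they differ sterically. The demand is benzylation of the less hindered c4 hydroxyl.

9 ⇒ 8 + 5. The c1–CH2 bond is cut. 5 is mirror-symmetric, so its two open positions are identical and Friedel–Crafts alkylation cannot give regioisomers. The molecule falls into two rings of similar size that both come from the same bromide. The demand is mono-alkylation, met by an excess of 5.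

8 ⇒ 7 ⇒ 6 ⇒ 5. The a6–C bond of the one-carbon handle and two O–CH2Ph bonds are cut. 6 is again symmetric with a single kind of open position, activated by all three oxygens, so formylation needs no selectivity.

5 ⇒ 4 ⇒ 2 ⇒ 1 (through 3). The C–Br bond is cut. Electrophilic bromination of 1 would be expected to go para to a hydroxyl and not between the two hydroxyls. Lithiation between two MOM ethers fixes the position instead. The price is a protection and a deprotection.

14 ⇒ 13 ⇒ 12 and 20 ⇒ 19 ⇒ 13. O–CH2Ph and O–CH3 bonds are cut and the acid is taken back to the aldehyde. Rings B and D diverge from one mono-benzyl ether, 13, in which the chelated ortho hydroxyl has been left free. That hydroxyl is then benzylated (ring B) or methylated (ring D); each alkylation must stop at the intended oxygen.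

## Other disconnections considered

Alternative 1: Ring A is taken apart at a4–a5 and a2–a3, with a5–a6 broken and re-formed in the forward direction. The forward step is a Danheiser benzannulation: cyclobutenone A2, carrying the C–D benzophenone on its C4 methylene, is heated with siloxyalkyne A3. Ring opening to a vinylketene, (2+2) addition, a second four-electron opening and a six-electron closure would give phenol A1.
- In favour: the oxygenation pattern and the position of the bridge are set by the pericyclic sequence, the conditions are neutral, and the silyl group at a4 marks the carbon that must carry K1.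
- Against: A2 needs C4-alkylation of a 3-methoxycyclobutenone enolate with a hindered, easily ionised benzylic halide that already contains K2. A1 still lacks K1, which would then have to be introduced between two oxygens by ipso-acylation with a doubly ortho-substituted aroyl electrophile, followed by silyl-to-benzyl exchange.
- Comparison: on structure it builds a benzene ring that the chosen plan takes intact from 1. On mechanism its regiochemistry is more secure than substituent-controlled aryne addition, and on that point it is the better of the two. It leaves the hard bond, the tetra-ortho ketone, to a later intermolecular step, whereas the chosen plan forms its ketone intramolecularly in the key step. Step economy is worse.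

Alternative 2: Ring B is cut at b1–b2. Tetraketone A5, a 1-aryl-octane-1,3,5,7-tetraone on ring A, would cyclise under mild base by aldol attack of C2 on the C7 ketone, dehydration and enolisation to give A4.
- In favour: the step is biomimetic, ring B appears with both hydroxyls and the methyl group already in place and needs no protection, and the K1 carbon is simply C1 of the chain. A4 is one hydrogenolysis from the target, which equals the chosen endgame with one benzyl group fewer.
- Against: A5 requires acylation of a triketone polyanion by a doubly ortho-substituted ring A ester in the presence of K2 and the acidic bridge CH2. The polyketone can also close through oxygen to pyranones or by other aldol modes.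
- Comparison: on structure it replaces a purchasable aromatic ring (12) by a chain that must be built. On mechanism its selectivity rests on relative carbonyl reactivity, not on a built-in directing element. It also says nothing about K2, which would still need a method of its own. Step economy is no better.

Alternative 3: The b1–K1 bond and the b2–CH2 bond are cut. CsF would convert silyl triflate A8 into an aryne, the enolate carbon of ring A β-ketoester A7 would add to b2, the b1 anion would close onto the ketone and the cyclobutoxide would fragment to A6.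
- In favour: it uses the same alkoxy-directed aryne regiocontrol and also forms a tetra-ortho ketone by insertion. The aryne partner A8 is small and can be used in excess while the valuable fragment is the nucleophile. On that point it is better than the chosen plan, where the aryne precursor is the advanced component.
- Against: A6 carries CH2CO2tBu where a methyl group is needed. Ester cleavage and decarboxylation of an ortho-acyl arylacetic acid are extra steps, and such acids tend to lactonise. Closure onto a ketone flanked by two benzyloxy groups is hindered, and A7 must itself be made from a congested ring A acid derivative.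
- Comparison: the mechanisms are of equal standing. The chosen plan delivers the correct substituents directly, with the c6 hydroxyl free and six benzyl groups to remove; alternative 3 needs seven benzyl groups and a degradation of the side chain, so it is longer.

Key step: step 17

Remark on the chemistry: 1 and 12 are taken as purchasable. The carbinol carbon formed in step 12 is racemic and becomes the K1 carbonyl carbon in step 14, so the route needs no stereocontrol.

## Route

Step 1
Reactants: 1 5-methoxyresorcinol (5-methoxybenzene-1,3-diol)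
Product: 2 1-methoxy-3,5-bis(methoxymethoxy)benzene
Conditions: NaH (2.4 equiv), MOMCl (2.4 equiv), THF, 0 °C to rt
Reagents that add atoms: chloromethyl methyl ether, COCCl
Why: Williamson-type O-alkylation of both sodium phenoxides; the MOM ethers serve as the directing groups for step 2 and are removable by mild acid.

Step 2
Reactants: 2 1-methoxy-3,5-bis(methoxymethoxy)benzene
Product: 4 2-bromo-5-methoxy-1,3-bis(methoxymethoxy)benzene, via aryllithium 3 (not isolated)
Conditions: n-BuLi (1.1 equiv), THF, 0 °C; then BrCH2CH2Br, −78 °C to rt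
Reagents that add atoms: 1,2-dibromoethane, BrCCBr
Why: Directed ortho-metalation; the carbon between the two MOM ethers is coordinated from both sides and should be lithiated in preference to the carbons next to the methoxy group. The aryllithium takes bromine from 1,2-dibromoethane with loss of ethene.

Step 3
Reactants: 4 2-bromo-5-methoxy-1,3-bis(methoxymethoxy)benzene
Product: 5 2-bromo-5-methoxybenzene-1,3-diol
Conditions: HCl (cat.), MeOH, 50 °C
Reagents that add atoms: none
Why: Acid-catalysed acetal exchange with methanol frees both phenols; the aryl bromide is inert to dilute acid.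

Step 4
Reactants: 5 2-bromo-5-methoxybenzene-1,3-diol
Product: 6 1,3-bis(benzyloxy)-2-bromo-5-methoxybenzene
Conditions: BnBr (2.3 equiv), K2CO3, DMF, 50 °C
Reagents that add atoms: benzyl bromide, BrCc1ccccc1
Why: Williamson etherification of both phenols; the product keeps the mirror symmetry that makes the next step unambiguous.

Step 5
Reactants: 6 1,3-bis(benzyloxy)-2-bromo-5-methoxybenzene
Product: 7 2,4-bis(benzyloxy)-3-bromo-6-methoxybenzaldehyde
Conditions: POCl3, DMF, 0 to 70 °C; then H2O
Reagents that add atoms: N,N-dimethylformamide, CN(C)C=O; water, O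
Why: Vilsmeier–Haack formylation; the two open positions of 6 are identical and each is ortho or para to all three ether oxygens, so only one aldehyde can form.

Step 6
Reactants: 7 2,4-bis(benzyloxy)-3-bromo-6-methoxybenzaldehyde
Product: 8 [2,4-bis(benzyloxy)-3-bromo-6-methoxyphenyl]methanol
Conditions: NaBH4, THF/MeOH, 0 °C
Reagents that add atoms: none
Why: Hydride reduction of the aldehyde; the electron-rich benzylic alcohol is used without storage because it ionises easily.

Step 7
Reactants: 8 [2,4-bis(benzyloxy)-3-bromo-6-methoxyphenyl]methanol; 5 2-bromo-5-methoxybenzene-1,3-diol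
Product: 9 4-{[2,4-bis(benzyloxy)-3-bromo-6-methoxyphenyl]methyl}-2-bromo-5-methoxybenzene-1,3-diol
Conditions: 5 (3 equiv), TsOH·H2O (10 mol %), MeCN, 0 °C to rt
Reagents that add atoms: none
Why: Friedel–Crafts benzylation; the trialkoxybenzyl cation from 8 is captured by the free diol 5, which is the most nucleophilic arene present and has two identical open positions. The excess of 5 suppresses a second alkylation and is recoverable.

Step 8
Reactants: 9 4-{[2,4-bis(benzyloxy)-3-bromo-6-methoxyphenyl]methyl}-2-bromo-5-methoxybenzene-1,3-diol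
Product: 10 3-(benzyloxy)-6-{[2,4-bis(benzyloxy)-3-bromo-6-methoxyphenyl]methyl}-2-bromo-5-methoxyphenol
Conditions: BnBr (1.05 equiv), K2CO3 (1.1 equiv), acetone, rt
Reagents that add atoms: benzyl bromide, BrCc1ccccc1
Why: Williamson etherification under steric control; the c6 hydroxyl sits between bromine and the diarylmethyl carbon and can hydrogen-bond to the ring A ether oxygens, whereas the c4 hydroxyl has an open ortho position and should react first.

Step 9
Reactants: 10 3-(benzyloxy)-6-{[2,4-bis(benzyloxy)-3-bromo-6-methoxyphenyl]methyl}-2-bromo-5-methoxyphenol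
Product: 11 [3-(benzyloxy)-6-{[2,4-bis(benzyloxy)-3-bromo-6-methoxyphenyl]methyl}-2-bromo-5-methoxyphenoxy]trimethylsilane
Conditions: HMDS, THF, 65 °C; evaporate, use crude
Reagents that add atoms: hexamethyldisilazane, C[Si](C)(C)N[Si](C)(C)C
Why: O-silylation of the phenol with ammonia as the only by-product; the moisture-sensitive silyl ether is carried on without purification.

Step 10
Reactants: 12 2,4-dihydroxy-6-methylbenzaldehyde
Product: 13 4-(benzyloxy)-2-hydroxy-6-methylbenzaldehyde
Conditions: BnBr (1.05 equiv), K2CO3 (1.1 equiv), acetone, 50 °C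
Reagents that add atoms: benzyl bromide, BrCc1ccccc1
Why: Selective Williamson etherification; the 2-hydroxyl is hydrogen-bonded to the formyl group and less nucleophilic, so the 4-hydroxyl is alkylated.

Step 11
Reactants: 13 4-(benzyloxy)-2-hydroxy-6-methylbenzaldehyde
Product: 14 2,4-bis(benzyloxy)-6-methylbenzaldehyde
Conditions: BnBr (1.3 equiv), K2CO3, DMF, 60 °C
Reagents that add atoms: benzyl bromide, BrCc1ccccc1
Why: Williamson etherification of the chelated phenol under more forcing conditions gives the ring B aldehyde.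

Step 12
Reactants: 11 [3-(benzyloxy)-6-{[2,4-bis(benzyloxy)-3-bromo-6-methoxyphenyl]methyl}-2-bromo-5-methoxyphenoxy]trimethylsilane; 14 2,4-bis(benzyloxy)-6-methylbenzaldehyde
Product: 16 [2,6-bis(benzyloxy)-3-{[4-(benzyloxy)-2-hydroxy-6-methoxy-3-(trimethylsilyl)phenyl]methyl}-4-methoxyphenyl][2,4-bis(benzyloxy)-6-methylphenyl]methanol (racemic), via dilithio intermediate 15 (not isolated)
Conditions: n-BuLi (2.2 equiv), THF, −78 °C; then 14 (1.3 equiv), −78 to 0 °C; aq. NH4Cl
Reagents that add atoms: none
Why: Double bromine–lithium exchange; the ring C aryllithium has an O–SiMe3 group beside it and undergoes the 1,3 O-to-C silyl shift (retro-Brook rearrangement) to the lithium phenoxide, while the ring A aryllithium, flanked only by benzyl ethers, persists and adds to aldehyde 14. The carbinol carbon is racemic and is oxidised in step 14; no ketone is present when butyllithium is used.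

Step 13
Reactants: 16 [2,6-bis(benzyloxy)-3-{[4-(benzyloxy)-2-hydroxy-6-methoxy-3-(trimethylsilyl)phenyl]methyl}-4-methoxyphenyl][2,4-bis(benzyloxy)-6-methylphenyl]methanol (racemic)
Product: 17 3-(benzyloxy)-6-({2,4-bis(benzyloxy)-3-[(2,4-bis(benzyloxy)-6-methylphenyl)(hydroxy)methyl]-6-methoxyphenyl}methyl)-5-methoxy-2-(trimethylsilyl)phenyl trifluoromethanesulfonate (racemic)
Conditions: PhNTf2 (1.3 equiv), Cs2CO3, MeCN, rt
Reagents that add atoms: N-phenylbis(trifluoromethanesulfonimide), O=S(=O)(N(c1ccccc1)S(=O)(=O)C(F)(F)F)C(F)(F)F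
Why: Sulfonyl transfer to the cesium phenoxide; carbonate does not deprotonate the hindered benzylic alcohol, and no strong acid is formed that could ionise it or cleave the aryl–silicon bond.

Step 14
Reactants: 17 3-(benzyloxy)-6-({2,4-bis(benzyloxy)-3-[(2,4-bis(benzyloxy)-6-methylphenyl)(hydroxy)methyl]-6-methoxyphenyl}methyl)-5-methoxy-2-(trimethylsilyl)phenyl trifluoromethanesulfonate (racemic)
Product: 18 3-(benzyloxy)-6-({2,4-bis(benzyloxy)-3-[2,4-bis(benzyloxy)-6-methylbenzoyl]-6-methoxyphenyl}methyl)-5-methoxy-2-(trimethylsilyl)phenyl trifluoromethanesulfonate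
Conditions: Dess–Martin periodinane, NaHCO3, CH2Cl2, 0 °C to rt
Reagents that add atoms: none
Why: Dess–Martin oxidation of the benzhydrol to ketone K1 under buffered conditions; aryl silane, triflate and benzyl ethers are inert.

Step 15
Reactants: 13 4-(benzyloxy)-2-hydroxy-6-methylbenzaldehyde
Product: 19 4-(benzyloxy)-2-methoxy-6-methylbenzaldehyde
Conditions: MeI (2 equiv), K2CO3, DMF, 40 °C
Reagents that add atoms: iodomethane, CI
Why: Williamson methylation of the remaining chelated phenol gives the ring D oxygenation pattern.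

Step 16
Reactants: 19 4-(benzyloxy)-2-methoxy-6-methylbenzaldehyde
Product: 20 4-(benzyloxy)-2-methoxy-6-methylbenzoic acid
Conditions: NaClO2, NaH2PO4, 2-methyl-2-butene (excess), t-BuOH/H2O, rt
Reagents that add atoms: sodium chlorite, [Na+].[O-]Cl=O
Why: Pinnick oxidation of a hindered aryl aldehyde; the alkene scavenges hypochlorous acid so the electron-rich ring is not chlorinated.

Step 17
Reactants: 18 3-(benzyloxy)-6-({2,4-bis(benzyloxy)-3-[2,4-bis(benzyloxy)-6-methylbenzoyl]-6-methoxyphenyl}methyl)-5-methoxy-2-(trimethylsilyl)phenyl trifluoromethanesulfonate; 20 4-(benzyloxy)-2-methoxy-6-methylbenzoic acid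
Product: 22 {2,6-bis(benzyloxy)-3-[(4-(benzyloxy)-3-{4-(benzyloxy)-2-methoxy-6-methylbenzoyl}-2-hydroxy-6-methoxyphenyl)methyl]-4-methoxyphenyl}[2,4-bis(benzyloxy)-6-methylphenyl]methanone, via aryne 21 (not isolated)
Conditions: 20 (3 equiv), CsF (6 equiv), THF, 125 °C, sealed tube
Reagents that add atoms: none
Why: Fluoride attacks silicon at c5 and triflate leaves from c6, giving aryne 21, while excess CsF keeps acid 20 as its carboxylate. The c4 benzyloxy group polarises the aryne so that the carboxylate oxygen adds at the remote carbon c6 and the negative charge develops at c5, next to the oxygen-bearing carbon. The c5 anion then attacks the carbonyl of the aryl ester just formed through a four-membered transition state, and the adduct opens to ketone K2 and the c6 phenoxide, which is protonated on work-up. The closest known reaction is fluoride-induced aryne insertion into the C–O bond of aromatic carboxylic acids to give ortho-hydroxyaryl ketones. No ring is closed and no stereocentre is formed. The regiochemistry needs the alkoxy effect at c4 to outweigh the steric effect of the CH2 substituent on c1. Acyl transfer must outrun protonation of the c5 anion, which the aprotic medium, excess CsF and high temperature favour. Excess carboxylate also makes intermolecular capture faster than attack of the a5 benzyloxy oxygen on c6.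

Step 18
Reactants: 22 {2,6-bis(benzyloxy)-3-[(4-(benzyloxy)-3-{4-(benzyloxy)-2-methoxy-6-methylbenzoyl}-2-hydroxy-6-methoxyphenyl)methyl]-4-methoxyphenyl}[2,4-bis(benzyloxy)-6-methylphenyl]methanone
Product: 23 {3-[(2,4-dihydroxy-3-{4-hydroxy-2-methoxy-6-methylbenzoyl}-6-methoxyphenyl)methyl]-2,6-dihydroxy-4-methoxyphenyl}(2,4-dihydroxy-6-methylphenyl)methanone (target)
Conditions: H2 (1 atm), 10 % Pd/C, EtOAc/MeOH, rt
Reagents that add atoms: none
Why: Hydrogenolysis of the six benzyl ethers; the twisted, tetra-ortho-substituted ketones and the aryl methyl ethers should react far more slowly, so the reaction is stopped once hydrogen uptake ends.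

## Compound list

1 | 5-methoxyresorcinol (5-methoxybenzene-1,3-diol) | COc1cc(O)cc(O)c1 | starting material
2 | 1-methoxy-3,5-bis(methoxymethoxy)benzene | COCOc1cc(OC)cc(OCOC)c1 | intermediate
3 | [4-methoxy-2,6-bis(methoxymethoxy)phenyl]lithium | COCOc1cc(OC)cc(OCOC)c1[Li] | intermediate (not isolated)
4 | 2-bromo-5-methoxy-1,3-bis(methoxymethoxy)benzene | COCOc1cc(OC)cc(OCOC)c1Br | intermediate
5 | 2-bromo-5-methoxybenzene-1,3-diol | COc1cc(O)c(Br)c(O)c1 | intermediate
6 | 1,3-bis(benzyloxy)-2-bromo-5-methoxybenzene | COc1cc(OCc2ccccc2)c(Br)c(OCc2ccccc2)c1 | intermediate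
7 | 2,4-bis(benzyloxy)-3-bromo-6-methoxybenzaldehyde | COc1cc(OCc2ccccc2)c(Br)c(OCc2ccccc2)c1C=O | intermediate
8 | [2,4-bis(benzyloxy)-3-bromo-6-methoxyphenyl]methanol | COc1cc(OCc2ccccc2)c(Br)c(OCc2ccccc2)c1CO | intermediate
9 | 4-{[2,4-bis(benzyloxy)-3-bromo-6-methoxyphenyl]methyl}-2-bromo-5-methoxybenzene-1,3-diol | COc1cc(OCc2ccccc2)c(Br)c(OCc2ccccc2)c1Cc1c(OC)cc(O)c(Br)c1O | intermediate
10 | 3-(benzyloxy)-6-{[2,4-bis(benzyloxy)-3-bromo-6-methoxyphenyl]methyl}-2-bromo-5-methoxyphenol | COc1cc(OCc2ccccc2)c(Br)c(OCc2ccccc2)c1Cc1c(OC)cc(OCc2ccccc2)c(Br)c1O | intermediate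
11 | [3-(benzyloxy)-6-{[2,4-bis(benzyloxy)-3-bromo-6-methoxyphenyl]methyl}-2-bromo-5-methoxyphenoxy]trimethylsilane | COc1cc(OCc2ccccc2)c(Br)c(OCc2ccccc2)c1Cc1c(OC)cc(OCc2ccccc2)c(Br)c1O[Si](C)(C)C | intermediate
12 | 2,4-dihydroxy-6-methylbenzaldehyde | Cc1cc(O)cc(O)c1C=O | starting material
13 | 4-(benzyloxy)-2-hydroxy-6-methylbenzaldehyde | Cc1cc(OCc2ccccc2)cc(O)c1C=O | intermediate
14 | 2,4-bis(benzyloxy)-6-methylbenzaldehyde | Cc1cc(OCc2ccccc2)cc(OCc2ccccc2)c1C=O | intermediate
15 | dilithio intermediate: ring A aryllithium at a4, ring C lithium phenoxide at c6 with SiMe3 on c5 | COc1cc(OCc2ccccc2)c([Li])c(OCc2ccccc2)c1Cc1c(OC)cc(OCc2ccccc2)c([Si](C)(C)C)c1O[Li] | intermediate (not isolated)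
16 | [2,6-bis(benzyloxy)-3-{[4-(benzyloxy)-2-hydroxy-6-methoxy-3-(trimethylsilyl)phenyl]methyl}-4-methoxyphenyl][2,4-bis(benzyloxy)-6-methylphenyl]methanol (racemic) | COc1cc(OCc2ccccc2)c(C(O)c2c(C)cc(OCc3ccccc3)cc2OCc2ccccc2)c(OCc2ccccc2)c1Cc1c(OC)cc(OCc2ccccc2)c([Si](C)(C)C)c1O | intermediate
17 | 3-(benzyloxy)-6-({2,4-bis(benzyloxy)-3-[(2,4-bis(benzyloxy)-6-methylphenyl)(hydroxy)methyl]-6-methoxyphenyl}methyl)-5-methoxy-2-(trimethylsilyl)phenyl trifluoromethanesulfonate (racemic) | COc1cc(OCc2ccccc2)c(C(O)c2c(C)cc(OCc3ccccc3)cc2OCc2ccccc2)c(OCc2ccccc2)c1Cc1c(OC)cc(OCc2ccccc2)c([Si](C)(C)C)c1OS(=O)(=O)C(F)(F)F | intermediate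
18 | 3-(benzyloxy)-6-({2,4-bis(benzyloxy)-3-[2,4-bis(benzyloxy)-6-methylbenzoyl]-6-methoxyphenyl}methyl)-5-methoxy-2-(trimethylsilyl)phenyl trifluoromethanesulfonate | COc1cc(OCc2ccccc2)c(C(=O)c2c(C)cc(OCc3ccccc3)cc2OCc2ccccc2)c(OCc2ccccc2)c1Cc1c(OC)cc(OCc2ccccc2)c([Si](C)(C)C)c1OS(=O)(=O)C(F)(F)F | intermediate
19 | 4-(benzyloxy)-2-methoxy-6-methylbenzaldehyde | COc1cc(OCc2ccccc2)cc(C)c1C=O | intermediate
20 | 4-(benzyloxy)-2-methoxy-6-methylbenzoic acid | COc1cc(OCc2ccccc2)cc(C)c1C(=O)O | intermediate
21 | c5–c6 aryne of ring C (c1 CH2 to the benzylated A–B benzophenone, c2 OMe, c4 OBn) | COc1cc(OCc2ccccc2)c(C(=O)c2c(C)cc(OCc3ccccc3)cc2OCc2ccccc2)c(OCc2ccccc2)c1CC1=C(OC)C=C(OCc2ccccc2)C#C1 | intermediate (not isolated)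
22 | {2,6-bis(benzyloxy)-3-[(4-(benzyloxy)-3-{4-(benzyloxy)-2-methoxy-6-methylbenzoyl}-2-hydroxy-6-methoxyphenyl)methyl]-4-methoxyphenyl}[2,4-bis(benzyloxy)-6-methylphenyl]methanone | COc1cc(OCc2ccccc2)c(C(=O)c2c(C)cc(OCc3ccccc3)cc2OCc2ccccc2)c(OCc2ccccc2)c1Cc1c(OC)cc(OCc2ccccc2)c(C(=O)c2c(C)cc(OCc3ccccc3)cc2OC)c1O | intermediate
23 | {3-[(2,4-dihydroxy-3-{4-hydroxy-2-methoxy-6-methylbenzoyl}-6-methoxyphenyl)methyl]-2,6-dihydroxy-4-methoxyphenyl}(2,4-dihydroxy-6-methylphenyl)methanone | COc1cc(O)c(C(=O)c2c(C)cc(O)cc2O)c(O)c1Cc1c(OC)cc(O)c(C(=O)c2c(C)cc(O)cc2OC)c1O | target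

## Step count and least certain steps

Total step count: 18. Longest linear sequence: 14 steps (steps 1–9, 12–14, 17 and 18). Steps 10–11 and 15–16 are side branches.

**Step 17 (key step).** The most likely failure is protonation of the c5 aryl anion before the acyl shift, which would stop at simple O-arylation of the acid. The carbonyl to be attacked is flanked by a methoxy and a methyl group, so the four-membered transfer is slow. Further risks are capture of the aryne by the a5 benzyloxy oxygen through a six-membered transition state, and loss of regiocontrol because of the substituent on c1.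
Fallback from 10 to 22, using a 1,3 O-to-C acyl shift triggered by bromine–lithium exchange (anionic Fries type) in place of the aryne. Acid 20 is converted with oxalyl chloride and catalytic DMF into 4-(benzyloxy)-2-methoxy-6-methylbenzoyl chloride F1. F1 acylates the free c6 hydroxyl of 10 (Et3N, DMAP, CH2Cl2) to give the aryl ester 3-(benzyloxy)-6-{[2,4-bis(benzyloxy)-3-bromo-6-methoxyphenyl]methyl}-2-bromo-5-methoxyphenyl 4-(benzyloxy)-2-methoxy-6-methylbenzoate F2. n-BuLi (2.2 equiv, THF, −78 °C) exchanges both bromines. The ring C aryllithium attacks the neighbouring ester and opens to K2 and the c6 phenoxide, and the ring A aryllithium is then trapped with 14. This gives the racemic carbinol [2,6-bis(benzyloxy)-3-({4-(benzyloxy)-3-[4-(benzyloxy)-2-methoxy-6-methylbenzoyl]-2-hydroxy-6-methoxyphenyl}methyl)-4-methoxyphenyl][2,4-bis(benzyloxy)-6-methylphenyl]methanol F3. Oxidation of the benzhydrol with MnO2 in CH2Cl2 returns to the route at 22.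

**Step 12.** What may go wrong: incomplete exchange at one of the two bromides; proton transfer to the ring A aryllithium, or anionic rearrangement of a flanking benzyl ether, before the aldehyde arrives; slow addition to the doubly ortho-substituted aldehyde.
Fallback from 6 to 18, making K1 before the bridge so that each organolithium event happens on its own. Exchange of 6 with n-BuLi and addition to 14 gives [2,6-bis(benzyloxy)-4-methoxyphenyl][2,4-bis(benzyloxy)-6-methylphenyl]methanol F4. Dess–Martin oxidation gives [2,6-bis(benzyloxy)-4-methoxyphenyl][2,4-bis(benzyloxy)-6-methylphenyl]methanone F5. Vilsmeier–Haack formylation, expected on the more activated ring A, gives 2,4-bis(benzyloxy)-3-[2,4-bis(benzyloxy)-6-methylbenzoyl]-6-methoxybenzaldehyde F6. NaBH4 reduces only the aldehyde to {2,6-bis(benzyloxy)-3-(hydroxymethyl)-4-methoxyphenyl}[2,4-bis(benzyloxy)-6-methylphenyl]methanone F7. Acid-catalysed alkylation of excess 5 gives {2,6-bis(benzyloxy)-3-[(3-bromo-2,4-dihydroxy-6-methoxyphenyl)methyl]-4-methoxyphenyl}[2,4-bis(benzyloxy)-6-methylphenyl]methanone F8. Selective benzylation gives {2,6-bis(benzyloxy)-3-[(4-(benzyloxy)-3-bromo-2-hydroxy-6-methoxyphenyl)methyl]-4-methoxyphenyl}[2,4-bis(benzyloxy)-6-methylphenyl]methanone F9. HMDS gives its trimethylsilyl ether {2,6-bis(benzyloxy)-3-[(4-(benzyloxy)-3-bromo-6-methoxy-2-(trimethylsilyloxy)phenyl)methyl]-4-methoxyphenyl}[2,4-bis(benzyloxy)-6-methylphenyl]methanone F10. n-BuLi (1.05 equiv, THF, −100 °C) followed by Tf2O then gives 18. The price is that the ketone is exposed to butyllithium in the last operation. This is tolerable only because exchange and the silyl shift are faster than addition to a tetra-ortho-substituted ketone.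

**Step 8.** What may go wrong: insufficient discrimination between the two ring C hydroxyls, both of which have a bromine neighbour, or double benzylation.
Fallback from 5 to 10, fixing the benzyl position by chelation before the bridge is made. Vilsmeier–Haack formylation of 5 gives 3-bromo-2,4-dihydroxy-6-methoxybenzaldehyde F11. BnBr (1 equiv) with KHCO3 alkylates the hydroxyl para to the formyl group and leaves the chelated one, giving 4-(benzyloxy)-3-bromo-2-hydroxy-6-methoxybenzaldehyde F12. NaBH4 gives 3-(benzyloxy)-2-bromo-6-(hydroxymethyl)-5-methoxyphenol F13, which is used at once. With catalytic TsOH it alkylates an excess of the symmetric arene 6, which has a single kind of open position, and delivers 10. This sequence also removes the dependence on mono-alkylation of 5 in step 7.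

**Step 13.** What may go wrong: slow sulfonylation of a phenol flanked by a silyl group and the bridge carbon, with ionisation or sulfonylation of the doubly benzylic alcohol if the conditions are forced.
Fallback from 16 to 18 with the order reversed. The benzhydrol of 16 is oxidised first with MnO2 in CH2Cl2 to {2,6-bis(benzyloxy)-3-[(4-(benzyloxy)-2-hydroxy-6-methoxy-3-(trimethylsilyl)phenyl)methyl]-4-methoxyphenyl}[2,4-bis(benzyloxy)-6-methylphenyl]methanone F14. With no ionisable alcohol left, the phenol is then triflated with Tf2O and pyridine at −78 to 0 °C to give 18.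

## Further compounds

F1 | step 17 | 4-(benzyloxy)-2-methoxy-6-methylbenzoyl chloride | COc1cc(OCc2ccccc2)cc(C)c1C(Cl)=O
F2 | step 17 | 3-(benzyloxy)-6-{[2,4-bis(benzyloxy)-3-bromo-6-methoxyphenyl]methyl}-2-bromo-5-methoxyphenyl 4-(benzyloxy)-2-methoxy-6-methylbenzoate | COc1cc(OCc2ccccc2)c(Br)c(OCc2ccccc2)c1Cc1c(OC)cc(OCc2ccccc2)c(Br)c1OC(=O)c1c(C)cc(OCc2ccccc2)cc1OC
F3 | step 17 | [2,6-bis(benzyloxy)-3-({4-(benzyloxy)-3-[4-(benzyloxy)-2-methoxy-6-methylbenzoyl]-2-hydroxy-6-methoxyphenyl}methyl)-4-methoxyphenyl][2,4-bis(benzyloxy)-6-methylphenyl]methanol (racemic) | COc1cc(OCc2ccccc2)c(C(O)c2c(C)cc(OCc3ccccc3)cc2OCc2ccccc2)c(OCc2ccccc2)c1Cc1c(OC)cc(OCc2ccccc2)c(C(=O)c2c(C)cc(OCc3ccccc3)cc2OC)c1O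
F4 | step 12 | [2,6-bis(benzyloxy)-4-methoxyphenyl][2,4-bis(benzyloxy)-6-methylphenyl]methanol | COc1cc(OCc2ccccc2)c(C(O)c2c(C)cc(OCc3ccccc3)cc2OCc2ccccc2)c(OCc2ccccc2)c1
F5 | step 12 | [2,6-bis(benzyloxy)-4-methoxyphenyl][2,4-bis(benzyloxy)-6-methylphenyl]methanone | COc1cc(OCc2ccccc2)c(C(=O)c2c(C)cc(OCc3ccccc3)cc2OCc2ccccc2)c(OCc2ccccc2)c1
F6 | step 12 | 2,4-bis(benzyloxy)-3-[2,4-bis(benzyloxy)-6-methylbenzoyl]-6-methoxybenzaldehyde | COc1cc(OCc2ccccc2)c(C(=O)c2c(C)cc(OCc3ccccc3)cc2OCc2ccccc2)c(OCc2ccccc2)c1C=O
F7 | step 12 | {2,6-bis(benzyloxy)-3-(hydroxymethyl)-4-methoxyphenyl}[2,4-bis(benzyloxy)-6-methylphenyl]methanone | COc1cc(OCc2ccccc2)c(C(=O)c2c(C)cc(OCc3ccccc3)cc2OCc2ccccc2)c(OCc2ccccc2)c1CO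
F8 | step 12 | {2,6-bis(benzyloxy)-3-[(3-bromo-2,4-dihydroxy-6-methoxyphenyl)methyl]-4-methoxyphenyl}[2,4-bis(benzyloxy)-6-methylphenyl]methanone | COc1cc(OCc2ccccc2)c(C(=O)c2c(C)cc(OCc3ccccc3)cc2OCc2ccccc2)c(OCc2ccccc2)c1Cc1c(OC)cc(O)c(Br)c1O
F9 | step 12 | {2,6-bis(benzyloxy)-3-[(4-(benzyloxy)-3-bromo-2-hydroxy-6-methoxyphenyl)methyl]-4-methoxyphenyl}[2,4-bis(benzyloxy)-6-methylphenyl]methanone | COc1cc(OCc2ccccc2)c(C(=O)c2c(C)cc(OCc3ccccc3)cc2OCc2ccccc2)c(OCc2ccccc2)c1Cc1c(OC)cc(OCc2ccccc2)c(Br)c1O
F10 | step 12 | {2,6-bis(benzyloxy)-3-[(4-(benzyloxy)-3-bromo-6-methoxy-2-(trimethylsilyloxy)phenyl)methyl]-4-methoxyphenyl}[2,4-bis(benzyloxy)-6-methylphenyl]methanone | COc1cc(OCc2ccccc2)c(C(=O)c2c(C)cc(OCc3ccccc3)cc2OCc2ccccc2)c(OCc2ccccc2)c1Cc1c(OC)cc(OCc2ccccc2)c(Br)c1O[Si](C)(C)C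
F11 | step 8 | 3-bromo-2,4-dihydroxy-6-methoxybenzaldehyde | COc1cc(O)c(Br)c(O)c1C=O
F12 | step 8 | 4-(benzyloxy)-3-bromo-2-hydroxy-6-methoxybenzaldehyde | COc1cc(OCc2ccccc2)c(Br)c(O)c1C=O
F13 | step 8 | 3-(benzyloxy)-2-bromo-6-(hydroxymethyl)-5-methoxyphenol | COc1cc(OCc2ccccc2)c(Br)c(O)c1CO
F14 | step 13 | {2,6-bis(benzyloxy)-3-[(4-(benzyloxy)-2-hydroxy-6-methoxy-3-(trimethylsilyl)phenyl)methyl]-4-methoxyphenyl}[2,4-bis(benzyloxy)-6-methylphenyl]methanone | COc1cc(OCc2ccccc2)c(C(=O)c2c(C)cc(OCc3ccccc3)cc2OCc2ccccc2)c(OCc2ccccc2)c1Cc1c(OC)cc(OCc2ccccc2)c([Si](C)(C)C)c1O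
A1 | alternative 1 | [2,6-bis(benzyloxy)-3-({2-hydroxy-6-methoxy-4-[(triisopropylsilyl)oxy]-3-(trimethylsilyl)phenyl}methyl)-4-methoxyphenyl][4-(benzyloxy)-2-methoxy-6-methylphenyl]methanone | COc1cc(O[Si](C(C)C)(C(C)C)C(C)C)c([Si](C)(C)C)c(O)c1Cc1c(OC)cc(OCc2ccccc2)c(C(=O)c2c(C)cc(OCc3ccccc3)cc2OC)c1OCc1ccccc1
A2 | alternative 1 | 4-({2,4-bis(benzyloxy)-3-[4-(benzyloxy)-2-methoxy-6-methylbenzoyl]-6-methoxyphenyl}methyl)-3-methoxycyclobut-2-en-1-one (racemic) | COC1=CC(=O)C1Cc1c(OC)cc(OCc2ccccc2)c(C(=O)c2c(C)cc(OCc3ccccc3)cc2OC)c1OCc1ccccc1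
A3 | alternative 1 | trimethyl({[tri(propan-2-yl)silyl]oxy}ethynyl)silane | C[Si](C)(C)C#CO[Si](C(C)C)(C(C)C)C(C)C
A4 | alternative 2 | {2,6-bis(benzyloxy)-3-[(2,4-bis(benzyloxy)-3-{4-(benzyloxy)-2-methoxy-6-methylbenzoyl}-6-methoxyphenyl)methyl]-4-methoxyphenyl}(2,4-dihydroxy-6-methylphenyl)methanone | COc1cc(OCc2ccccc2)c(C(=O)c2c(C)cc(O)cc2O)c(OCc2ccccc2)c1Cc1c(OC)cc(OCc2ccccc2)c(C(=O)c2c(C)cc(OCc3ccccc3)cc2OC)c1OCc1ccccc1
A5 | alternative 2 | 1-{2,6-bis(benzyloxy)-3-[(2,4-bis(benzyloxy)-3-{4-(benzyloxy)-2-methoxy-6-methylbenzoyl}-6-methoxyphenyl)methyl]-4-methoxyphenyl}octane-1,3,5,7-tetrone | COc1cc(OCc2ccccc2)c(C(=O)CC(=O)CC(=O)CC(C)=O)c(OCc2ccccc2)c1Cc1c(OC)cc(OCc2ccccc2)c(C(=O)c2c(C)cc(OCc3ccccc3)cc2OC)c1OCc1ccccc1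
A6 | alternative 3 | tert-butyl 2-[3,5-bis(benzyloxy)-2-{2,6-bis(benzyloxy)-3-[(2,4-bis(benzyloxy)-3-{4-(benzyloxy)-2-methoxy-6-methylbenzoyl}-6-methoxyphenyl)methyl]-4-methoxybenzoyl}phenyl]acetate | COc1cc(OCc2ccccc2)c(C(=O)c2c(CC(=O)OC(C)(C)C)cc(OCc3ccccc3)cc2OCc2ccccc2)c(OCc2ccccc2)c1Cc1c(OC)cc(OCc2ccccc2)c(C(=O)c2c(C)cc(OCc3ccccc3)cc2OC)c1OCc1ccccc1
A7 | alternative 3 | tert-butyl 3-{2,6-bis(benzyloxy)-3-[(2,4-bis(benzyloxy)-3-{4-(benzyloxy)-2-methoxy-6-methylbenzoyl}-6-methoxyphenyl)methyl]-4-methoxyphenyl}-3-oxopropanoate | COc1cc(OCc2ccccc2)c(C(=O)CC(=O)OC(C)(C)C)c(OCc2ccccc2)c1Cc1c(OC)cc(OCc2ccccc2)c(C(=O)c2c(C)cc(OCc3ccccc3)cc2OC)c1OCc1ccccc1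
A8 | alternative 3 | 3,5-bis(benzyloxy)-2-(trimethylsilyl)phenyl trifluoromethanesulfonate | C[Si](C)(C)c1c(OCc2ccccc2)cc(OCc2ccccc2)cc1OS(=O)(=O)C(F)(F)F
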